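**Assumption:** reagents that only deliver a protecting group, a sulfonyl group or a one- or two-carbon unit (TBSCl, Comins' reagent, MeMgBr, MeI, CO, lithium acetylide–EDA, the vinyliodonium salt) are treated as reagents; every numbered starting material has at most eight non-hydrogen atoms.

## Retrosynthetic overview

1. Target ⇒ its TBS ether ⇒ (Z)-enol triflate (Pd reductive carbonylation) ⇒ B-alkyl Suzuki union of ring vinyl compound 16 with epoxy alkenyl iodide 27.
2. 16 ⇒ α-methyl-α-vinyl cyclohexanone 15 (MeCeCl2) ⇒ one-carbon ring enlargement of cyclopentanone 9 by a β-oxido carbenoid 1,2-shift, with vinylation of the ring-expanded enolate (quaternary centre).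
3. 9 ⇒ 3-acetylcyclopent-2-enone 4 by Cu-catalysed asymmetric conjugate addition and enolate O-triflation (side-arm stereocentre plus Z enol geometry); 4 ⇒ 3-methoxycyclopentenone + ethyl vinyl ether.
4. 27 ⇒ alkyne 25 (methylboration, iodination) ⇒ homonerol 22 (directed asymmetric epoxidation, iodide, acetylide) ⇒ homoprenyl bromide + propyne + oxirane (carbocupration).
5. Rings: the carbocycle is bought as a cyclopentenone and enlarged to the cyclohexanone in step 5; the oxirane is made in step 8, before fragment union.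

## Route

Step 1
Reactants: 1 3-methoxycyclopent-2-en-1-one; 2 ethyl vinyl ether
Product: 4 3-acetylcyclopent-2-en-1-one, via (1-ethoxyethenyl)lithium 3 (not isolated)
Conditions: 2, t-BuLi, THF, −78 → 0 °C; 1, −78 °C; then 2 M HCl, rt
Reagents that add atoms: water, O
Why: 1,2-addition of the acyl-anion equivalent to the vinylogous ester, then acid-mediated Stork–Danheiser transposition and enol-ether hydrolysis, gives the ene-dione; no stereocentre is formed.

Step 2
Reactants: 5 3-bromopropan-1-ol
Product: 6 (3-bromopropoxy)(tert-butyl)dimethylsilane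
Conditions: TBSCl, imidazole, CH2Cl2, 0 °C → rt
Reagents that add atoms: tert-butyldimethylsilyl chloride, CC(C)(C)[Si](C)(C)Cl
Why: standard silylation (Corey protocol) of the primary alcohol so that the bromide can be turned into a Grignard reagent.

Step 3
Reactants: 4 3-acetylcyclopent-2-en-1-one; 6 (3-bromopropoxy)(tert-butyl)dimethylsilane
Product: 9 (1Z)-1-[(2R)-2-{3-[(tert-butyldimethylsilyl)oxy]propyl}-3-oxocyclopentylidene]ethyl trifluoromethanesulfonate, via Grignard reagent 7 (not isolated), via bromomagnesium Z-enolate 8 (not isolated)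
Conditions: 6, Mg, THF; CuBr·SMe2 (5 mol %), Josiphos (6 mol %; the antipode that gives (R)-9), t-BuOMe, −78 °C, slow addition of 4; then Comins' reagent, THF, −78 → 0 °C; water
Reagents that add atoms: N-(5-chloropyridin-2-yl)bis(trifluoromethanesulfonimide) (Comins' reagent), O=S(=O)(N(c1ccc(Cl)cn1)S(=O)(=O)C(F)(F)F)C(F)(F)F
Why: Cu(I)/Josiphos-catalysed asymmetric conjugate addition of the Grignard reagent occurs at the unsubstituted β-carbon of the acetyl enone through the Mg-bridged s-cis conformer, so the ligand sets the (R) side-arm centre while the (Z)-O-enolate (O syn to the new centre) is formed and O-triflated with retention (enolate trapping).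

Step 4
Reactants: 9 enol triflate ketone from step 3; 10 1,1-dibromoethane
Product: 12 (1Z)-1-[(2R,3S)-3-(1,1-dibromoethyl)-2-{3-[(tert-butyldimethylsilyl)oxy]propyl}-3-hydroxycyclopentylidene]ethyl trifluoromethanesulfonate (major carbinol epimer shown; both epimers converge in step 5), via (1,1-dibromoethyl)lithium 11 (not isolated)
Conditions: 10, LDA, THF/Et2O, −100 °C; then 9 (used at once after step 3); AcOH, −100 °C
Reagents that add atoms: none
Why: nucleophilic 1,2-addition of the weakly basic lithium carbenoid at −100 °C (first half of the Nozaki–Yamamoto homologation) outruns enolisation of the β,γ-unsaturated ketone and occurs anti to the side arm; the new carbinol centre is destroyed in step 5.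

Step 5
Reactants: 12 dibromo carbinol from step 4
Product: 15 (1Z)-1-[(2R,3S)-3-ethenyl-3-methyl-2-{3-[(tert-butyldimethylsilyl)oxy]propyl}-4-oxocyclohexylidene]ethyl trifluoromethanesulfonate, via chloromagnesium β-oxido carbenoid 13 (not isolated), via ring-expanded chloromagnesium enolate 14 (not isolated)
Conditions: i-PrMgCl (2.2 equiv), THF, −78 → −20 °C; then ethenyl(4-methoxyphenyl)iodonium triflate, −78 → 0 °C; water
Reagents that add atoms: ethenyl(4-methoxyphenyl)iodonium trifluoromethanesulfonate, C=C[I+]c1ccc(OC)cc1.[O-]S(=O)(=O)C(F)(F)F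
Why: Proposed new method: Br/Mg exchange on the gem-dibromide gives a β-oxido magnesium carbenoid whose 1,2-shift (the allylic, more substituted ring carbon migrates with retention as bromide leaves) enlarges the ring to the regiodefined tetrasubstituted enolate 14, which is C-vinylated by the vinyl-λ3-iodane through enolate–iodine(III) ligand coupling on the face anti to the pseudo-axial side arm (A1,3 strain with the enol triflate), setting the quaternary centre; the closest known reactions are the β-oxido carbenoid (Nozaki–Yamamoto) ring expansion of cyclic ketones and the α-arylation/alkenylation of enolates with diaryl- and alkenyl(aryl)iodonium salts, which have not been merged or used on such a hindered magnesium enolate.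

Step 6
Reactants: 15 vinyl ketone from step 5
Product: 16 (1Z)-1-[(2R,3S,4S)-3-ethenyl-4-hydroxy-3,4-dimethyl-2-{3-[(tert-butyldimethylsilyl)oxy]propyl}cyclohexylidene]ethyl trifluoromethanesulfonate
Conditions: MeMgBr, CeCl3, THF, −78 °C; water
Reagents that add atoms: methylmagnesium bromide, C[Mg]Br
Why: organocerium 1,2-addition (Imamoto conditions) to the hindered ketone; the side arm, held axial by A1,3 strain with the exocyclic enol triflate, blocks its own face, so methyl enters anti to the arm and to the ring methyl, giving the (S)-carbinol with OH cis to both.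

Step 7
Reactants: 17 5-bromo-2-methylpent-2-ene; 18 propyne; 19 oxirane
Product: 22 (3Z)-4,8-dimethylnona-3,7-dien-1-ol, via homoprenylmagnesium bromide 20 (not isolated), via Z-alkenylcopper 21 (not isolated)
Conditions: 17, Mg, THF; CuBr·SMe2 (1 equiv), Et2O/Me2S, −45 °C; 18, −25 °C; 1-lithiopent-1-yne, HMPA, 19, −78 → −20 °C; aq NH4Cl
Reagents that add atoms: none
Why: Normant carbocupration: syn addition of the homoprenylcopper across propyne fixes the Z trisubstituted olefin, and the derived mixed alkynyl cuprate opens oxirane with retention of olefin geometry.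

Step 8
Reactants: 22 (3Z)-4,8-dimethylnona-3,7-dien-1-ol
Product: 23 2-[(2R,3S)-3-methyl-3-(4-methylpent-3-en-1-yl)oxiran-2-yl]ethan-1-ol
Conditions: VO(Oi-Pr)3 (1 mol %), (R,R)-cyclohexanediamine-derived bis-hydroxamic acid ligand (2 mol %; the antipode that gives the (2R,3S)-epoxide), cumene hydroperoxide, toluene, rt
Reagents that add atoms: cumene hydroperoxide, CC(C)(OO)c1ccccc1
Why: Yamamoto vanadium–bis-hydroxamic acid epoxidation of a homoallylic alcohol is OH-directed, so only the proximal olefin reacts, and the chiral ligand selects the face, giving the cis (2R,3S)-epoxide from the Z alkene.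

Step 9
Reactants: 23 epoxy alcohol from step 8
Product: 24 (2R,3S)-2-(2-iodoethyl)-3-methyl-3-(4-methylpent-3-en-1-yl)oxirane
Conditions: I2, PPh3, imidazole, CH2Cl2, 0 °C
Reagents that add atoms: iodine, II
Why: Appel-type (Garegg–Samuelsson) iodination of the primary alcohol under imidazole buffering leaves the trisubstituted epoxide intact.

Step 10
Reactants: 24 epoxy iodide from step 9
Product: 25 (2R,3S)-2-(but-3-yn-1-yl)-3-methyl-3-(4-methylpent-3-en-1-yl)oxirane
Conditions: lithium acetylide–ethylenediamine complex, DMSO, 15 °C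
Reagents that add atoms: lithium acetylide ethylenediamine complex, [Li]C#C.NCCN
Why: SN2 alkylation of the acetylide by the primary iodide; the hindered trisubstituted epoxide is not opened.

Step 11
Reactants: 25 epoxy alkyne from step 10
Product: 26 2-{(1E)-2-methyl-4-[(2R,3S)-3-methyl-3-(4-methylpent-3-en-1-yl)oxiran-2-yl]but-1-en-1-yl}-4,4,5,5-tetramethyl-1,3,2-dioxaborolane
Conditions: CuCl (5 mol %), Xantphos (5 mol %), B2pin2, NaOt-Bu, MeI, THF, rt
Reagents that add atoms: bis(pinacolato)diboron, CC1(C)OB(OC1(C)C)B1OC(C)(C)C(C)(C)O1; iodomethane, CI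
Why: Cu-catalysed syn borylcupration of the terminal alkyne (boron to the terminal carbon) and trapping of the alkenylcopper with MeI (methylboration) give the (E)-2-methylalkenyl boronate under basic, Lewis-acid-free conditions that the epoxide tolerates.

Step 12
Reactants: 26 alkenyl boronate from step 11
Product: 27 (2R,3S)-2-[(3E)-4-iodo-3-methylbut-3-en-1-yl]-3-methyl-3-(4-methylpent-3-en-1-yl)oxirane
Conditions: NaOH (aq), then I2, THF, 0 °C
Reagents that add atoms: iodine, II
Why: base-first iododeboronation (Brown) proceeds through the boronate ate complex with retention, giving the (E)-alkenyl iodide.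

Step 13
Reactants: 16 ring vinyl alcohol from step 6; 27 alkenyl iodide from step 12
Product: 29 (1Z)-1-[(2R,3S,4S)-4-hydroxy-3,4-dimethyl-3-{(3E)-4-methyl-6-[(2R,3S)-3-methyl-3-(4-methylpent-3-en-1-yl)oxiran-2-yl]hex-3-en-1-yl}-2-{3-[(tert-butyldimethylsilyl)oxy]propyl}cyclohexylidene]ethyl trifluoromethanesulfonate, via B-alkyl-9-BBN 28 (not isolated)
Conditions: 9-BBN (2.2 equiv), THF, 0 °C → rt; then 27, PdCl2(dppf) (5 mol %), AsPh3, Cs2CO3, DMF/H2O, rt
Reagents that add atoms: none
Why: 9-BBN hydroborates only the monosubstituted vinyl group, and the B-alkyl Suzuki–Miyaura coupling joins it to the alkenyl iodide with retention of E geometry, because Pd(0) inserts into the unhindered C–I bond much faster than into the tetrasubstituted enol triflate.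

Step 14
Reactants: 29 coupled enol triflate from step 13
Product: 30 (2Z)-2-[(2R,3S,4S)-4-hydroxy-3,4-dimethyl-3-{(3E)-4-methyl-6-[(2R,3S)-3-methyl-3-(4-methylpent-3-en-1-yl)oxiran-2-yl]hex-3-en-1-yl}-2-{3-[(tert-butyldimethylsilyl)oxy]propyl}cyclohexylidene]propanal
Conditions: Pd(PPh3)4 (5 mol %), CO (1 atm), LiCl, Bu3SnH (slow addition), THF, 50 °C
Reagents that add atoms: carbon monoxide, [C-]#[O+]
Why: Pd-catalysed reductive carbonylation of the alkenyl triflate (Stille formylation) replaces OTf by CHO with retention of alkene geometry, giving the (Z)-enal; slow hydride addition avoids conjugate reduction.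

Step 15
Reactants: 30 silyl-protected enal from step 14
Product: 31 (2Z)-2-[(2R,3S,4S)-4-hydroxy-2-(3-hydroxypropyl)-3,4-dimethyl-3-{(3E)-4-methyl-6-[(2R,3S)-3-methyl-3-(4-methylpent-3-en-1-yl)oxiran-2-yl]hex-3-en-1-yl}cyclohexylidene]propanal (CNP0179098.1)
Conditions: TBAF, AcOH (1:1), THF, 0 °C → rt
Reagents that add atoms: none
Why: fluoride-mediated silyl ether cleavage, buffered with acetic acid, spares the epoxide and avoids base-induced enal isomerisation.

## Compound list

1 | 3-methoxycyclopent-2-en-1-one | COC1=CC(=O)CC1 | starting material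
2 | ethyl vinyl ether | C=COCC | starting material
3 | (1-ethoxyethenyl)lithium | [Li]C(=C)OCC | intermediate
4 | 3-acetylcyclopent-2-en-1-one | CC(=O)C1=CC(=O)CC1 | intermediate
5 | 3-bromopropan-1-ol | OCCCBr | starting material
6 | (3-bromopropoxy)(tert-butyl)dimethylsilane | CC(C)(C)[Si](C)(C)OCCCBr | intermediate
7 | {3-[(tert-butyldimethylsilyl)oxy]propyl}magnesium bromide | CC(C)(C)[Si](C)(C)OCCC[Mg]Br | intermediate
8 | bromomagnesium (1Z)-1-[(2R)-2-{3-[(tert-butyldimethylsilyl)oxy]propyl}-3-oxocyclopentylidene]ethan-1-olate | O=C1[C@H](CCCO[Si](C)(C)C(C)(C)C)/C(=C(/C)O[Mg]Br)CC1 | intermediate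
9 | (1Z)-1-[(2R)-2-{3-[(tert-butyldimethylsilyl)oxy]propyl}-3-oxocyclopentylidene]ethyl trifluoromethanesulfonate | O=C1[C@H](CCCO[Si](C)(C)C(C)(C)C)/C(=C(/C)OS(=O)(=O)C(F)(F)F)CC1 | intermediate
10 | 1,1-dibromoethane | CC(Br)Br | starting material
11 | (1,1-dibromoethyl)lithium | [Li]C(C)(Br)Br | intermediate
12 | (1Z)-1-[(2R,3S)-3-(1,1-dibromoethyl)-2-{3-[(tert-butyldimethylsilyl)oxy]propyl}-3-hydroxycyclopentylidene]ethyl trifluoromethanesulfonate | CC(Br)(Br)[C@@]1(O)[C@H](CCCO[Si](C)(C)C(C)(C)C)/C(=C(/C)OS(=O)(=O)C(F)(F)F)CC1 | intermediate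
13 | chloromagnesium β-oxido carbenoid of 12 (carbenoid carbon unassigned) | CC(Br)([Mg]Cl)[C@@]1(O[Mg]Cl)[C@H](CCCO[Si](C)(C)C(C)(C)C)/C(=C(/C)OS(=O)(=O)C(F)(F)F)CC1 | intermediate
14 | chloromagnesium enolate of the ring-expanded 2-methylcyclohexanone | CC1=C(O[Mg]Cl)CC/C(=C(\C)OS(=O)(=O)C(F)(F)F)[C@H]1CCCO[Si](C)(C)C(C)(C)C | intermediate
15 | (1Z)-1-[(2R,3S)-3-ethenyl-3-methyl-2-{3-[(tert-butyldimethylsilyl)oxy]propyl}-4-oxocyclohexylidene]ethyl trifluoromethanesulfonate | C=C[C@@]1(C)[C@H](CCCO[Si](C)(C)C(C)(C)C)/C(=C(/C)OS(=O)(=O)C(F)(F)F)CCC1=O | intermediate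
16 | (1Z)-1-[(2R,3S,4S)-3-ethenyl-4-hydroxy-3,4-dimethyl-2-{3-[(tert-butyldimethylsilyl)oxy]propyl}cyclohexylidene]ethyl trifluoromethanesulfonate | C=C[C@@]1(C)[C@H](CCCO[Si](C)(C)C(C)(C)C)/C(=C(/C)OS(=O)(=O)C(F)(F)F)CC[C@]1(C)O | intermediate
17 | 5-bromo-2-methylpent-2-ene | CC(C)=CCCBr | starting material
18 | propyne | CC#C | starting material
19 | oxirane | C1CO1 | starting material
20 | (4-methylpent-3-en-1-yl)magnesium bromide | CC(C)=CCC[Mg]Br | intermediate
21 | [(1Z)-2,6-dimethylhepta-1,5-dien-1-yl]copper | CC(C)=CCC/C(C)=C\[Cu] | intermediate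
22 | (3Z)-4,8-dimethylnona-3,7-dien-1-ol | CC(C)=CCC/C(C)=C\CCO | intermediate
23 | 2-[(2R,3S)-3-methyl-3-(4-methylpent-3-en-1-yl)oxiran-2-yl]ethan-1-ol | CC(C)=CCC[C@]1(C)O[C@@H]1CCO | intermediate
24 | (2R,3S)-2-(2-iodoethyl)-3-methyl-3-(4-methylpent-3-en-1-yl)oxirane | CC(C)=CCC[C@]1(C)O[C@@H]1CCI | intermediate
25 | (2R,3S)-2-(but-3-yn-1-yl)-3-methyl-3-(4-methylpent-3-en-1-yl)oxirane | CC(C)=CCC[C@]1(C)O[C@@H]1CCC#C | intermediate
26 | 2-{(1E)-2-methyl-4-[(2R,3S)-3-methyl-3-(4-methylpent-3-en-1-yl)oxiran-2-yl]but-1-en-1-yl}-4,4,5,5-tetramethyl-1,3,2-dioxaborolane | CC(C)=CCC[C@]1(C)O[C@@H]1CC/C(C)=C/B1OC(C)(C)C(C)(C)O1 | intermediate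
27 | (2R,3S)-2-[(3E)-4-iodo-3-methylbut-3-en-1-yl]-3-methyl-3-(4-methylpent-3-en-1-yl)oxirane | CC(C)=CCC[C@]1(C)O[C@@H]1CC/C(C)=C/I | intermediate
28 | B-alkyl-9-BBN from 16 (9-BBN on the terminal carbon of the former vinyl group; drawn as the free alcohol) | C1CCC2CCCC1B2CC[C@@]1(C)[C@H](CCCO[Si](C)(C)C(C)(C)C)/C(=C(/C)OS(=O)(=O)C(F)(F)F)CC[C@]1(C)O | intermediate
29 | (1Z)-1-[(2R,3S,4S)-4-hydroxy-3,4-dimethyl-3-{(3E)-4-methyl-6-[(2R,3S)-3-methyl-3-(4-methylpent-3-en-1-yl)oxiran-2-yl]hex-3-en-1-yl}-2-{3-[(tert-butyldimethylsilyl)oxy]propyl}cyclohexylidene]ethyl trifluoromethanesulfonate | CC(C)=CCC[C@]1(C)O[C@@H]1CC/C(C)=C/CC[C@@]1(C)[C@H](CCCO[Si](C)(C)C(C)(C)C)/C(=C(/C)OS(=O)(=O)C(F)(F)F)CC[C@]1(C)O | intermediate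
30 | (2Z)-2-[(2R,3S,4S)-4-hydroxy-3,4-dimethyl-3-{(3E)-4-methyl-6-[(2R,3S)-3-methyl-3-(4-methylpent-3-en-1-yl)oxiran-2-yl]hex-3-en-1-yl}-2-{3-[(tert-butyldimethylsilyl)oxy]propyl}cyclohexylidene]propanal | CC(C)=CCC[C@]1(C)O[C@@H]1CC/C(C)=C/CC[C@@]1(C)[C@H](CCCO[Si](C)(C)C(C)(C)C)/C(=C(/C)C=O)CC[C@]1(C)O | intermediate
31 | (2Z)-2-[(2R,3S,4S)-4-hydroxy-2-(3-hydroxypropyl)-3,4-dimethyl-3-{(3E)-4-methyl-6-[(2R,3S)-3-methyl-3-(4-methylpent-3-en-1-yl)oxiran-2-yl]hex-3-en-1-yl}cyclohexylidene]propanal | CC(C)=CCC[C@]1(C)O[C@@H]1CC/C(C)=C/CC[C@@]1(C)[C@H](CCCO)/C(=C(/C)C=O)CC[C@]1(C)O | target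

## Step count and risks

Total step count: 15. Longest linear sequence: 9 (steps 7–15).

**Risk 1, step 3 (asymmetric conjugate addition with enolate triflation).** The ene-dione may suffer 1,2-addition or give low ee, the enolate geometry rests on the s-cis argument, and ketone 9 is base-sensitive. The fallback sets out from 4 and comes back at 9. Allyl alcohol is silylated to tert-butyldimethyl(prop-2-en-1-yloxy)silane F1, which is hydrozirconated with Cp2Zr(H)Cl to chlorobis(cyclopentadienyl){3-[(tert-butyldimethylsilyl)oxy]propyl}zirconium F2. This alkylzirconium is added to 4 at room temperature under Cu(I)/phosphoramidite catalysis (alkylzirconium conjugate addition, no 1,2-addition), giving the zirconium (Z)-enolate F3, which is O-triflated in the same flask with Comins' reagent to return 9.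

**Risk 2, step 5 (the proposed ring expansion–vinylation).** The carbenoid shift could choose the wrong ring carbon, or the magnesium enolate could fail to couple with the iodane. The fallback uses known chemistry only, sets out from 12 and comes back at 15. The established β-oxido carbenoid ring enlargement is run as before (or with n-BuLi at −95 °C), and enolate 14 is trapped with acetaldehyde in an ordinary aldol addition, again anti to the side arm, to give the 2-(1-hydroxyethyl)-2-methylcyclohexanone aldol adduct F4. Mesylation (MsCl, Et3N) gives the mesylate F5, and E2 elimination with DBU toward the only available β-hydrogens (the methyl group) furnishes vinyl ketone 15.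

**Risk 3, step 13 (Suzuki coupling in the presence of the enol triflate).** If Pd(0) attacks the triflate, the fallback sets out from 16 and comes back at 30. The triflate is first converted by Pd-catalysed methoxycarbonylation (Pd(OAc)2, dppf, CO, MeOH, Et3N) into the methyl (Z)-enoate F6. Hydroboration with 9-BBN gives the B-alkyl-9-BBN F7, and Suzuki coupling with 27 gives the coupled methyl ester F8. DIBAL-H at −78 °C reduces the ester to the allylic alcohol F9, and MnO2 oxidises only this allylic alcohol to enal 30.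

## Further compounds

F1 | step 3 | tert-butyldimethyl(prop-2-en-1-yloxy)silane | C=CCO[Si](C)(C)C(C)(C)C
F2 | step 3 | chlorobis(cyclopentadienyl){3-[(tert-butyldimethylsilyl)oxy]propyl}zirconium | CC(C)(C)[Si](C)(C)OCCC[Zr](Cl)(C1C=CC=C1)C1C=CC=C1
F3 | step 3 | zirconium (Z)-enolate (analogue of 8 with O–ZrCp2Cl) | O=C1[C@H](CCCO[Si](C)(C)C(C)(C)C)/C(=C(/C)O[Zr](Cl)(C2C=CC=C2)C2C=CC=C2)CC1
F4 | step 5 | aldol adduct (15 with CH(OH)CH3 in place of the vinyl group; carbinol centre unassigned) | CC(O)[C@@]1(C)[C@H](CCCO[Si](C)(C)C(C)(C)C)/C(=C(/C)OS(=O)(=O)C(F)(F)F)CCC1=O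
F5 | step 5 | methanesulfonate of F4 | CC(OS(C)(=O)=O)[C@@]1(C)[C@H](CCCO[Si](C)(C)C(C)(C)C)/C(=C(/C)OS(=O)(=O)C(F)(F)F)CCC1=O
F6 | step 13 | methyl (2Z)-2-[(2R,3S,4S)-3-ethenyl-4-hydroxy-3,4-dimethyl-2-{3-[(tert-butyldimethylsilyl)oxy]propyl}cyclohexylidene]propanoate | C=C[C@@]1(C)[C@H](CCCO[Si](C)(C)C(C)(C)C)/C(=C(/C)C(=O)OC)CC[C@]1(C)O
F7 | step 13 | B-alkyl-9-BBN from F6 | C1CCC2CCCC1B2CC[C@@]1(C)[C@H](CCCO[Si](C)(C)C(C)(C)C)/C(=C(/C)C(=O)OC)CC[C@]1(C)O
F8 | step 13 | coupled methyl (Z)-enoate (29 with CO2Me in place of OTf) | CC(C)=CCC[C@]1(C)O[C@@H]1CC/C(C)=C/CC[C@@]1(C)[C@H](CCCO[Si](C)(C)C(C)(C)C)/C(=C(/C)C(=O)OC)CC[C@]1(C)O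
F9 | step 13 | allylic alcohol (30 with CH2OH in place of CHO) | CC(C)=CCC[C@]1(C)O[C@@H]1CC/C(C)=C/CC[C@@]1(C)[C@H](CCCO[Si](C)(C)C(C)(C)C)/C(=C(/C)CO)CC[C@]1(C)O
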